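**Retrosynthetic overview**
1. The sulfate and the free acid come last: C7–OSO3H from C7–OH, and the (2E,4E)-dienoate from a C1 aldehyde by a vinylogous Horner–Wadsworth–Emmons olefination.
2. Ring B is closed by the C6–C7 bond: a sparteine-controlled α-lithiated O-carbamate at C7 displaces a primary chloride at C6, which creates the C7 carbinol centre by reagent control with its oxygen already in place.
3. Enabling feature: in ring B, C7 is a secondary carbinol carbon (it bears the sulfated oxygen), flanked by the methyl-bearing C8 and by C6, an unsubstituted CH2 two atoms from the ring-fusion carbon C4a. C7 can therefore be a configurationally stable α-oxy carbanion and C6 a primary electrophile on the two cis arms at C4a and C8a of ring A.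
4. Ring A with its four stereocentres (C1, C2, C4a, C8a) and the C3=C4 alkene comes from one endo-selective, organocatalytic Diels–Alder reaction of a (Z,E,E)-triene with an (E)-enal; C8 comes from methyl (S)-3-hydroxy-2-methylpropanoate.
5. Order of ring formation: ring A (step 8), then ring B (step 10).

Key step: step 10

Remark: the locants C1–C8a of the target's octahydronaphthalene are used for all intermediates (ring A = C1, C2, C3, C4, C4a, C8a; ring B = C4a, C5, C6, C7, C8, C8a), also where a monocyclic precursor is meant.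
Remark (assumption): the (5R)-imidazolidinone is taken to expose the α-Re face of the enal, the mirror image of the known behaviour of its (5S) antipode. (−)-Sparteine is taken to remove the pro-S hydrogen of the O-alkyl carbamate, with substitution under retention.

**Step 1**
Reactants: 1 (E)-2-methylbut-2-enal; 2 2-(triphenylphosphoranylidene)propanal
Product: 3 (2E,4E)-2,4-dimethylhexa-2,4-dienal
Conditions: toluene, 110 °C
Reagents that add atoms: 2 2-(triphenylphosphoranylidene)propanal, CC(C=O)=P(c1ccccc1)(c1ccccc1)c1ccccc1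
Why: Wittig olefination with a formyl-stabilised ylide gives the (E)-trisubstituted enal and leaves the existing (E)-alkene untouched.

**Step 2**
Reactants: 3 (2E,4E)-2,4-dimethylhexa-2,4-dienal; 4 [3-(tert-butyldimethylsilyloxy)propyl]triphenylphosphonium bromide
Product: 5 tert-butyl{[(3Z,5E,7E)-5,7-dimethylnona-3,5,7-trien-1-yl]oxy}dimethylsilane
Conditions: NaN(SiMe3)2, THF, −78 → 0 °C
Reagents that add atoms: 4 [3-(tert-butyldimethylsilyloxy)propyl]triphenylphosphonium bromide, CC(C)(C)[Si](C)(C)OCCC[P+](c1ccccc1)(c1ccccc1)c1ccccc1.[Br-]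
Why: Salt-free Wittig olefination with a non-stabilised ylide should give the (Z)-disubstituted alkene under kinetic control, which puts the future C5–C6 arm on the inside of the diene.

**Step 3**
Reactants: 5 triene silyl ether
Product: 6 (3Z,5E,7E)-5,7-dimethylnona-3,5,7-trien-1-ol
Conditions: Bu4NF, THF, 0 → 23 °C
Reagents that add atoms: none
Why: Fluoride-induced desilylation frees the primary alcohol and touches nothing else.

**Step 4**
Reactants: 6 (3Z,5E,7E)-5,7-dimethylnona-3,5,7-trien-1-ol
Product: 7 (2E,4E,6Z)-9-chloro-3,5-dimethylnona-2,4,6-triene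
Conditions: N-chlorosuccinimide, PPh3, CH2Cl2, 0 → 23 °C
Reagents that add atoms: N-chlorosuccinimide, O=C1CCC(=O)N1Cl
Why: Appel-type chlorination (chlorophosphonium activation, then SN2 by chloride) converts the primary alcohol to the chloride under neutral conditions that spare the acid-sensitive triene.

**Step 5**
Reactants: 8 methyl (S)-3-hydroxy-2-methylpropanoate
Product: 9 methyl (S)-3-[(diisopropylcarbamoyl)oxy]-2-methylpropanoate
Conditions: i-Pr2NC(O)Cl, pyridine, DMAP (cat.), 70 °C
Reagents that add atoms: N,N-diisopropylcarbamoyl chloride, CC(C)N(C(C)C)C(Cl)=O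
Why: O-Carbamoylation under nucleophilic catalysis installs the group that later directs lithiation at C7; the stereocentre (future C8) is not involved.

**Step 6**
Reactants: 9 carbamate ester
Product: 10 (S)-2-methyl-3-oxopropyl diisopropylcarbamate
Conditions: i-Bu2AlH, CH2Cl2, −78 °C; aqueous sodium potassium tartrate work-up
Reagents that add atoms: none
Why: Partial reduction of the methyl ester stops at the aluminium hemiacetal at low temperature and gives the aldehyde on work-up; the hindered carbamate is not reduced and cold, non-basic handling keeps the α-centre.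

**Step 7**
Reactants: 10 (S)-2-methyl-3-oxopropyl diisopropylcarbamate; 11 (triphenylphosphoranylidene)acetaldehyde
Product: 12 (R,E)-2-methyl-5-oxopent-3-en-1-yl diisopropylcarbamate
Conditions: toluene, 50 °C
Reagents that add atoms: 11 (triphenylphosphoranylidene)acetaldehyde, O=CC=P(c1ccccc1)(c1ccccc1)c1ccccc1
Why: Wittig olefination with the formyl-stabilised ylide gives the (E)-enal without added base, so the α-stereocentre (future C8) is kept.

**Step 8**
Reactants: 7 (2E,4E,6Z)-9-chloro-3,5-dimethylnona-2,4,6-triene; 12 (R,E)-2-methyl-5-oxopent-3-en-1-yl diisopropylcarbamate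
Product: 13 (1S,2R,5S,6S)-2-[(E)-but-2-en-2-yl]-5-(2-chloroethyl)-6-[(R)-1-(diisopropylcarbamoyloxy)propan-2-yl]-3-methylcyclohex-3-ene-1-carbaldehyde
Conditions: (5R)-5-benzyl-2,2,3-trimethylimidazolidin-4-one·HClO4 (20 mol %), MeCN–H2O (95:5), −10 → 4 °C
Reagents that add atoms: none
Why: Iminium-activated Diels–Alder reaction: the imidazolidinone forms the (E)-iminium ion of 12 and shields its α-Si face, so the diene unit C4–C7 of 7 adds to the α-Re face through the endo transition state with the (Z)-terminus bonding to the β-carbon, which should set C1/C2 cis (outside butenyl group), C1/C8a trans ((E)-dienophile) and C4a/C8a cis (inside arm of the (Z)-alkene).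

**Step 9**
Reactants: 13 Diels–Alder aldehyde
Product: 14 dimethyl acetal of 13 (1-dimethoxymethyl in place of 1-formyl; stereocentres as in 13)
Conditions: HC(OMe)3, MeOH, pyridinium p-toluenesulfonate (cat.), 23 °C
Reagents that add atoms: trimethyl orthoformate, COC(OC)OC; methanol, CO
Why: Acid-catalysed acetalisation masks the aldehyde against the organolithium base of step 10; the mild acid should leave C1 and the alkenes unchanged.

**Step 10**
Reactants: 14 dimethyl acetal of 13
Product: 16 (1S,2R,4aS,7S,8R,8aS)-2-[(E)-but-2-en-2-yl]-1-(dimethoxymethyl)-3,8-dimethyl-1,2,4a,5,6,7,8,8a-octahydronaphthalen-7-yl diisopropylcarbamate, via (S)-α-lithio carbamate 15 (not isolated)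
Conditions: s-BuLi, (−)-sparteine, Et2O, −78 °C; then −78 → −40 °C
Reagents that add atoms: none
Why: Proposed new method: s-BuLi·(−)-sparteine, held by the carbamate carbonyl, removes the pro-S hydrogen at C7 to give the configurationally stable (S)-α-oxy organolithium 15, whose C–Li bond then displaces the primary chloride at C6 with retention at C7; the closest known reaction types are the sparteine-mediated lithiation–substitution of O-alkyl carbamates, their intramolecular cycloalkylation onto allylic chlorides to five-membered rings, and the lithiation–cyclisation of N-Boc-N-(chloroalkyl)benzylamines onto primary chlorides to six-membered rings. Ring B is closed in the 6-exo-tet mode. The new stereocentre C7 (S) is set by the chiral diamine (reagent control) and already carries its oxygen, so no later redox adjustment is needed, while C4a, C8 and C8a are carried through unchanged. The step needs selection between the two diastereotopic C7 hydrogens against the neighbouring C8 centre, and chemoselectivity over allylic deprotonation at C2 and over loss of HCl; the carbamate-directed, diamine-bound base should secure the first two, and the unhindered primary chloride two atoms from C4a together with the low temperature the last.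

**Step 11**
Reactants: 16 ring B-closed carbamate acetal
Product: 18 (1S,2R,4aS,7S,8R,8aS)-2-[(E)-but-2-en-2-yl]-7-hydroxy-3,8-dimethyl-1,2,4a,5,6,7,8,8a-octahydronaphthalene-1-carbaldehyde, via hydroxy dimethyl acetal 17 (not isolated)
Conditions: LiAlH4, THF, 65 °C; then HCl (0.5 M), THF–H2O, 23 °C
Reagents that add atoms: water, O
Why: Hydride attack at the carbamate carbonyl releases the C7 alkoxide with the C7–O bond untouched (retention), and dilute aqueous acid then hydrolyses the dimethyl acetal to the aldehyde.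

**Step 12**
Reactants: 18 hydroxy aldehyde; 19 triethyl 4-phosphonocrotonate
Product: 20 ethyl (2E,4E)-5-[(1S,2R,4aS,7S,8R,8aR)-2-[(E)-but-2-en-2-yl]-7-hydroxy-3,8-dimethyl-1,2,4a,5,6,7,8,8a-octahydronaphthalen-1-yl]penta-2,4-dienoate
Conditions: LiN(SiMe3)2, THF, −78 → 0 °C
Reagents that add atoms: 19 triethyl 4-phosphonocrotonate, CCOC(=O)/C=C/CP(=O)(OCC)OCC
Why: Vinylogous Horner–Wadsworth–Emmons olefination adds four carbons and should give the (2E,4E)-dienoate under thermodynamic control; addition of the aldehyde at low temperature protects C1.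

**Step 13**
Reactants: 20 hydroxy dienoate
Product: 21 ethyl (2E,4E)-5-[(1S,2R,4aS,7S,8R,8aR)-2-[(E)-but-2-en-2-yl]-3,8-dimethyl-7-(sulfooxy)-1,2,4a,5,6,7,8,8a-octahydronaphthalen-1-yl]penta-2,4-dienoate
Conditions: SO3·pyridine, DMF, 23 °C
Reagents that add atoms: sulfur trioxide–pyridine complex, [O-]S(=O)(=O)[n+]1ccccc1
Why: O-Sulfation of the only hydroxyl group takes place at oxygen, so C7 keeps its configuration.

**Step 14**
Reactants: 21 sulfated ethyl ester
Product: 22 (2E,4E)-5-[(1S,2R,4aS,7S,8R,8aR)-2-[(E)-but-2-en-2-yl]-3,8-dimethyl-7-(sulfooxy)-1,2,4a,5,6,7,8,8a-octahydronaphthalen-1-yl]penta-2,4-dienoic acid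
Conditions: LiOH, THF–MeOH–H2O, 23 °C; then HCl (1 M) to pH 2, 0 °C
Reagents that add atoms: lithium hydroxide, [Li+].[OH-]
Why: Saponification cleaves the ethyl ester while the monoalkyl sulfate anion is inert to hydroxide, and cold acidification gives the free acid form.

**Compound list**
1 | (E)-2-methylbut-2-enal | C/C=C(\C)C=O | starting material
2 | 2-(triphenylphosphoranylidene)propanal | CC(C=O)=P(c1ccccc1)(c1ccccc1)c1ccccc1 | starting material
3 | (2E,4E)-2,4-dimethylhexa-2,4-dienal | C/C=C(\C)/C=C(\C)C=O | intermediate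
4 | [3-(tert-butyldimethylsilyloxy)propyl]triphenylphosphonium bromide | CC(C)(C)[Si](C)(C)OCCC[P+](c1ccccc1)(c1ccccc1)c1ccccc1.[Br-] | starting material
5 | tert-butyl{[(3Z,5E,7E)-5,7-dimethylnona-3,5,7-trien-1-yl]oxy}dimethylsilane | C/C=C(\C)/C=C(\C)/C=C\CCO[Si](C)(C)C(C)(C)C | intermediate
6 | (3Z,5E,7E)-5,7-dimethylnona-3,5,7-trien-1-ol | C/C=C(\C)/C=C(\C)/C=C\CCO | intermediate
7 | (2E,4E,6Z)-9-chloro-3,5-dimethylnona-2,4,6-triene | C/C=C(\C)/C=C(\C)/C=C\CCCl | intermediate
8 | methyl (S)-3-hydroxy-2-methylpropanoate | C[C@@H](CO)C(=O)OC | starting material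
9 | methyl (S)-3-[(diisopropylcarbamoyl)oxy]-2-methylpropanoate | C[C@@H](COC(=O)N(C(C)C)C(C)C)C(=O)OC | intermediate
10 | (S)-2-methyl-3-oxopropyl diisopropylcarbamate | C[C@@H](COC(=O)N(C(C)C)C(C)C)C=O | intermediate
11 | (triphenylphosphoranylidene)acetaldehyde | O=CC=P(c1ccccc1)(c1ccccc1)c1ccccc1 | starting material
12 | (R,E)-2-methyl-5-oxopent-3-en-1-yl diisopropylcarbamate | O=C/C=C/[C@@H](C)COC(=O)N(C(C)C)C(C)C | intermediate
13 | (1S,2R,5S,6S)-2-[(E)-but-2-en-2-yl]-5-(2-chloroethyl)-6-[(R)-1-(diisopropylcarbamoyloxy)propan-2-yl]-3-methylcyclohex-3-ene-1-carbaldehyde | C/C=C(\C)[C@@H]1C(C)=C[C@@H](CCCl)[C@@H]([C@@H](C)COC(=O)N(C(C)C)C(C)C)[C@@H]1C=O | intermediate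
14 | dimethyl acetal of 13 (stereocentres as in 13) | C/C=C(\C)[C@@H]1C(C)=C[C@@H](CCCl)[C@@H]([C@@H](C)COC(=O)N(C(C)C)C(C)C)[C@@H]1C(OC)OC | intermediate
15 | (S)-α-lithio carbamate of 14 (lithium at C7, sparteine-bound) | C/C=C(\C)[C@@H]1C(C)=C[C@@H](CCCl)[C@@H]([C@@H](C)[C@H]([Li])OC(=O)N(C(C)C)C(C)C)[C@@H]1C(OC)OC | intermediate
16 | (1S,2R,4aS,7S,8R,8aS)-2-[(E)-but-2-en-2-yl]-1-(dimethoxymethyl)-3,8-dimethyl-1,2,4a,5,6,7,8,8a-octahydronaphthalen-7-yl diisopropylcarbamate (target locants) | C/C=C(\C)[C@@H]1C(C)=C[C@H]2CC[C@H](OC(=O)N(C(C)C)C(C)C)[C@H](C)[C@H]2[C@@H]1C(OC)OC | intermediate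
17 | (1S,2R,4aS,7S,8R,8aS)-2-[(E)-but-2-en-2-yl]-1-(dimethoxymethyl)-3,8-dimethyl-1,2,4a,5,6,7,8,8a-octahydronaphthalen-7-ol (target locants) | C/C=C(\C)[C@@H]1C(C)=C[C@H]2CC[C@H](O)[C@H](C)[C@H]2[C@@H]1C(OC)OC | intermediate
18 | (1S,2R,4aS,7S,8R,8aS)-2-[(E)-but-2-en-2-yl]-7-hydroxy-3,8-dimethyl-1,2,4a,5,6,7,8,8a-octahydronaphthalene-1-carbaldehyde | C/C=C(\C)[C@@H]1C(C)=C[C@H]2CC[C@H](O)[C@H](C)[C@H]2[C@@H]1C=O | intermediate
19 | triethyl 4-phosphonocrotonate | CCOC(=O)/C=C/CP(=O)(OCC)OCC | starting material
20 | ethyl (2E,4E)-5-[(1S,2R,4aS,7S,8R,8aR)-2-[(E)-but-2-en-2-yl]-7-hydroxy-3,8-dimethyl-1,2,4a,5,6,7,8,8a-octahydronaphthalen-1-yl]penta-2,4-dienoate | C/C=C(\C)[C@@H]1C(C)=C[C@H]2CC[C@H](O)[C@H](C)[C@H]2[C@@H]1/C=C/C=C/C(=O)OCC | intermediate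
21 | ethyl (2E,4E)-5-[(1S,2R,4aS,7S,8R,8aR)-2-[(E)-but-2-en-2-yl]-3,8-dimethyl-7-(sulfooxy)-1,2,4a,5,6,7,8,8a-octahydronaphthalen-1-yl]penta-2,4-dienoate | C/C=C(\C)[C@@H]1C(C)=C[C@H]2CC[C@H](OS(=O)(=O)O)[C@H](C)[C@H]2[C@@H]1/C=C/C=C/C(=O)OCC | intermediate
22 | (2E,4E)-5-[(1S,2R,4aS,7S,8R,8aR)-2-[(E)-but-2-en-2-yl]-3,8-dimethyl-7-(sulfooxy)-1,2,4a,5,6,7,8,8a-octahydronaphthalen-1-yl]penta-2,4-dienoic acid | C/C=C(\C)[C@@H]1C(C)=C[C@H]2CC[C@H](OS(=O)(=O)O)[C@H](C)[C@H]2[C@@H]1/C=C/C=C/C(=O)O | target

**Totals**
Total step count: 14. Longest linear sequence: 11 steps (steps 1–4, then 8–14).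

**Steps most likely to fail**

1. Step 10 (Proposed new method). The ring closure at C6 may be too slow at the temperatures at which the lithiated carbamate keeps its configuration. Then 1,2-carbamoyl migration, loss of HCl, or loss of diamine control at C7 (mismatch with the neighbouring C8 centre) could take over. The fallback uses known chemistry, sets out from 14 and returns at 17. The carbamate of 14 is cleaved with i-Bu2AlH (CH2Cl2, 23 °C) to the chloro alcohol F1. Dess–Martin oxidation gives the chloro aldehyde F2, and Finkelstein exchange (NaI, acetone, 56 °C) the iodo aldehyde F3. A samarium diiodide Barbier cyclisation (SmI2, THF–HMPA, −78 → 0 °C) closes the same C6–C7 bond and gives the carbinol mixture F4, epimeric at C7. Dess–Martin oxidation of F4 gives the C7 ketone F5 (buffered, so that C8 is not enolised). Corey–Bakshi–Shibata reduction with the (R)-methyl-oxazaborolidine and BH3·SMe2 (−30 °C) then sets C7 by reagent control and gives 17, which step 11 hydrolyses to 18.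

2. Step 8. The (Z)-configured diene terminus may react too slowly with the iminium ion, the (Z)-alkene may isomerise under the acid co-catalyst, or endo and facial control may be poor. The fallback sets out from 10 and returns at 13. Horner–Wadsworth–Emmons olefination of 10 with (R)-4-benzyl-3-[(diethoxyphosphoryl)acetyl]oxazolidin-2-one (LiCl, i-Pr2NEt, MeCN) gives the (E)-enoyl imide F6. Its chelate with Et2AlCl is a far stronger dienophile and should add 7 at −78 → −30 °C (CH2Cl2) under auxiliary control on the α-Re face, giving the imide adduct F7. LiBH4 (THF, MeOH, 0 °C) removes the auxiliary and gives the primary alcohol F8, and Dess–Martin oxidation returns 13.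

3. Step 12. The α-branched aldehyde may epimerise at C1 under the basic conditions (helped by reversible closure of the C7 hydroxyl onto the aldehyde), and geometric control may be poor in the one-step four-carbon olefination. The fallback sets out from 18 and returns at 20. A base-free Wittig reaction of 18 with 11 (toluene, 60 °C) gives the (E)-enal F9, in which C1 is no longer α to a carbonyl group. A second two-carbon olefination with triethyl phosphonoacetate (LiCl, DBU, MeCN, 23 °C) then gives 20.

Further compounds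
F1 | step 10 | chloro alcohol: 14 with CH2OH in place of the carbamate-bearing CH2 | C/C=C(\C)[C@@H]1C(C)=C[C@@H](CCCl)[C@@H]([C@@H](C)CO)[C@@H]1C(OC)OC
F2 | step 10 | chloro aldehyde: F1 oxidised at C7 | C/C=C(\C)[C@@H]1C(C)=C[C@@H](CCCl)[C@@H]([C@@H](C)C=O)[C@@H]1C(OC)OC
F3 | step 10 | iodo aldehyde: F2 with iodide at C6 | C/C=C(\C)[C@@H]1C(C)=C[C@@H](CCI)[C@@H]([C@@H](C)C=O)[C@@H]1C(OC)OC
F4 | step 10 | ring B-closed carbinol, mixture of C7 epimers of 17 | C/C=C(\C)[C@@H]1C(C)=C[C@H]2CCC(O)[C@H](C)[C@H]2[C@@H]1C(OC)OC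
F5 | step 10 | C7 ketone of 17 | C/C=C(\C)[C@@H]1C(C)=C[C@H]2CCC(=O)[C@H](C)[C@H]2[C@@H]1C(OC)OC
F6 | step 8 | (R)-4-benzyl-3-[(R,E)-5-(diisopropylcarbamoyloxy)-4-methylpent-2-enoyl]oxazolidin-2-one | O=C(/C=C/[C@@H](C)COC(=O)N(C(C)C)C(C)C)N1[C@H](Cc2ccccc2)COC1=O
F7 | step 8 | imide adduct: 13 with the N-acyl (R)-4-benzyloxazolidin-2-one in place of the formyl group | C/C=C(\C)[C@@H]1C(C)=C[C@@H](CCCl)[C@@H]([C@@H](C)COC(=O)N(C(C)C)C(C)C)[C@@H]1C(=O)N2[C@H](Cc3ccccc3)COC2=O
F8 | step 8 | primary alcohol: 13 with CH2OH in place of the formyl group | C/C=C(\C)[C@@H]1C(C)=C[C@@H](CCCl)[C@@H]([C@@H](C)COC(=O)N(C(C)C)C(C)C)[C@@H]1CO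
F9 | step 12 | (E)-enal: two-carbon homologue of 18 at C1 | C/C=C(\C)[C@@H]1C(C)=C[C@H]2CC[C@H](O)[C@H](C)[C@H]2[C@@H]1/C=C/C=O
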